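The earlier runs and the new flask were generated by integration on assumed constants, and the scatter is random.

The partner reaches this flask by dissolving from the solid reagent, and you want to know how much left-handed product stands at 20 min.

| setting | epsilon | beta | delta | flask |
|---|---|---|---|---|
| left-handed substrate | 0.10 M | 0.10 M | 0.15 M | 0.10 M |
| right-handed substrate | 0.10 M | 0.10 M | 0.15 M | 0.10 M |
| solid reagent | 0.31 M | 0.48 M | 0.22 M | 0.220 M |
| remark | run made earlier | run made earlier | run made earlier |  |
| time |  |  |  | 20 min |

| run | time / min | left-handed product / % | left-handed substrate / % |
|---|---|---|---|
| epsilon | 3.00 | 1.3 | 49.2 |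
| epsilon | 8.00 | 5.6 | 45.2 |
| epsilon | 15.0 | 15.1 | 39.2 |
| epsilon | 25.0 | 25.5 | 30.4 |
| beta | 3.00 | 1.1 | 48.7 |
| beta | 8.00 | 5.8 | 46.1 |
| beta | 15.0 | 14.2 | 39.8 |
| beta | 25.0 | 25.4 | 30.5 |
| delta | 2.00 | 1.2 | 50.7 |
| delta | 4.00 | 2.1 | 49.4 |
| delta | 10.0 | 8.5 | 44.2 |
| delta | 25.0 | 23.1 | 32.8 |

(readings scatter by 0.5 percentage points)

- partner is single-handed; left-handed substrate and right-handed substrate are mirror images of each other, charged as a racemate, each of them at the stated concentration
- as a solid, counted per litre of solution: solid reagent
- reactions considered so far: partner + left-handed substrate -> left-handed product; left-handed substrate <-> right-handed substrate; solid reagent <-> partner; partner + right-handed substrate -> right-handed product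
- at the start none of the solid reagent is in solution
- the handed part of partner does not stay in what it makes, so the products of the two hands are mirror images too

* the left-handed product standing at 20 min, as a percentage of the left-handed substrate and right-handed substrate together charged
* the change that raises the amount of left-handed product at 20 min, in percent of the left-handed substrate and right-handed substrate together charged most ("none" if none brings more than 2 percentage points) (Wednesday's / Thursday's / none)
* amount of left-handed product at 20 min, in percent of the left-handed substrate and right-handed substrate together charged, after Wednesday's

- Wednesday's: doubling the dissolution coefficient of the solid reagent, all else as stated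
- Thursday's: doubling the solubility of the solid reagent, all else as stated

Work in powers of ten. Between 15.0 min and 25.0 min in the epsilon run, the left-handed substrate falls at a rate that gives a decade time of 90.6 min, the minutes a tenfold fall takes on this pseudo-first-order reading. You may carry it to the flask because the epsilon and beta runs read 25.5 % and 25.4 % of left-handed product at 25.0 min, nearly the same, on different solid charges. My reckoning from the 15.0 min reading leaves 34.5 % of left-handed substrate in the flask at 20 min. Taking the right-handed substrate as equal, the two substrates have lost 0.0619 M, less than the 0.220 M of solid charged. The epsilon run puts 65.1 % of such a loss into left-handed product, so I expect 20.1 %.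

The forecast, holding that “excess solid doesn't set the rate”, says 20.5 %, slightly above my figure, with Thursday's as the best change and 25.5 % after Wednesday's.

The flask gives 20.1 %. Thursday's is the best change, adding 15 percentage points, more than the 6 points from Wednesday's, which reaches 26.0 %.

    partner + left-handed substrate → left-handed product (k = 0.0101 L mol⁻¹ s⁻¹)
    left-handed substrate ⇌ right-handed substrate (k = 0.0126 s⁻¹)
    solid reagent ⇌ partner, rate k3*(cs3 - [partner]) while solid is left; crystals form when [partner] > cs3 (solubility = 0.0820 M, k = 0.00223 s⁻¹)
    partner + right-handed substrate → right-handed product (k = 0.00505 L mol⁻¹ s⁻¹)

At 20 min this flask holds 34.7 % of left-handed substrate, where the decade time put 34.5 %, and 35.1 % of right-handed substrate, and the partner uses left-handed substrate at 0.042 of the forward rate of its turning into right-handed substrate. Now read the same charge at 30 min. The decade time, from the same 15.0 min reading, gives 26.8 % of left-handed substrate, and the same share gives 30.2 % of left-handed product. That neighbouring flask holds 27.0 % of left-handed substrate and 30.4 % of left-handed product.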